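## The problem

The target is a bibenzyl with no stereocentre, so the whole difficulty is regiochemical. Ring A is numbered here C1 to C6: C1 carries the methoxy group, C2 is the only CH, C3 carries the free phenol, C4 and C6 each carry a 4-hydroxybenzyl group, and C5 carries the CH2CH2 bridge to ring B. Ring B bears a third 4-hydroxybenzyl group ortho to the bridge and a phenol para to that benzyl group. Ring A therefore has three contiguous carbon substituents (benzyl, arylethyl, benzyl) between two meta oxygens; electrophilic substitution of a resorcinol does not deliver this cleanly, because the position between the oxygens (C2) competes. Apart from the single O-methyl group ring A is locally symmetric, so the two oxygens must be told apart at some stage, and four further phenols must be unveiled at the end without touching the methyl ether. The free pentaphenol is electron-rich: the 4-hydroxybenzyl–arene bonds can be cleaved by strong acid through ipso protonation, and the phenols and diarylmethane CH2 groups are prone to oxidation, so the last operations should be neutral and reductive. The feature that opens the key step is that C1–C2–C3, with 1,3-dioxygenation and an unsubstituted C2, is the imprint of an ester carbon, an activated methylene and a ketone. C2–C3–C4 with the C4 benzyl group is a 3-oxo-5-arylpentanoate, and C1–C6–C5 with the C6 benzyl group and the bridge is a 2-benzylpenta-2,3-dienoate whose central allene carbon is C5. The two chains together are already at the resorcinol oxidation level, so a Michael/Dieckmann sequence should give the arene without any oxidation.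

## Retrosynthesis

**Protecting groups.** The target 22 is traced back to the tetrabenzyl ether 21 by cutting four O–benzyl bonds. Hydrogenolysis is neutral, spares the methyl ether and the diarylmethane CH2 groups, and the C3 phenol of 21 is already free. Benzyl ethers are preferred to silyl or methyl ethers because they survive the strong bases of the fragment syntheses and leave no selectivity problem at the end.

**Carboxyl group at C2.** Phenol 21 is traced back to the tert-butyl 2-hydroxy-6-methoxybenzoate 19 through the acid 20, by adding a carboxyl group at C2. This ester is the activating group of the annulation, it blocks C2, and it is the handle that distinguishes the two oxygens. A 2,6-dioxygenated benzoic acid loses CO2 readily, so the removal costs one operation.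

**O-Methyl group.** Ester 19 comes from the symmetric 2,6-dihydroxybenzoate 18 by cutting the O–CH3 bond. Methylating at the benzoate stage is preferred to methylating the decarboxylated resorcinol: after the first alkylation the remaining hydroxyl is locked in a hydrogen bond to the ester carbonyl and should react much more slowly, whereas the free resorcinol offers only statistical control.

**Ring A (key disconnection).** Benzoate 18 is cut at C4–C5 and C1–C2 into the keto ester 16 and the racemic allenoate 14. The neighbouring cuts, such as C–benzyl bonds on an existing arene, leave the C4/C5/C6 regiochemistry open; this cut fixes every substituent in the open chains. The forward reaction must add the γ-carbon of the dianion of 16 to the central allene carbon, and the remaining enolate must then acylate on the methyl ester. The precursors are two chains with no ring A at all.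

**Allenoate.** Compound 14 is cut at the C5=C6 double bond into the fully substituted stabilized ylide 11 and the ketene 13, which is generated from the acid chloride 12 of propanoic acid 7. The carboxyl carbon of 7 becomes C5. This Wittig allenation is the standard entry to α-substituted 2,3-dienoates and joins two fragments of similar size.

**Ylide and keto ester.** Ylide 11 arises from methyl (triphenylphosphoranylidene)acetate 8 and 4-(benzyloxy)benzyl chloride 9 through the phosphonium salt 10. Keto ester 16 arises from tert-butyl acetoacetate 15 and the same chloride 9 by dianion γ-alkylation. One commercial benzyl chloride thus supplies both benzyl groups of ring A.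

**Ring B acid.** Acid 7 is cut at the alkene of cinnamic acid 6 (selective hydrogenation) and at the aryl–vinyl bond (Heck reaction of bromide 5 with acrylic acid). The diarylmethane 5 comes from carbinol 4 by ionic deoxygenation. Carbinol 4 comes from aldehyde 2 and the Grignard reagent 3, and 2 from 2-bromo-4-hydroxybenzaldehyde 1. In 1 the formyl carbon sits para to the oxygen, as the benzyl group of ring B must, and the bromine sits where the bridge starts.

## Roads not taken

**Alternative 1:** The cut runs through the C5–CH2 bond and the C6–benzylic carbon bond of ring A. Fluoride would release the C5–C6 aryne from the silyl triflate A2. The enolate of keto ester A3 adds at C5, the aryl anion at C6 closes on the ketone, and the benzocyclobutenoxide fragments to the acyl-alkylation product A1.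
- Merits: the reaction type is documented; the ring A oxygens are differentiated from the start; the C1 methoxy group polarizes the aryne so that the carbon nucleophile goes to C5 as required.
- Weak points: A2 is itself a pentasubstituted arene that already carries one benzyl group and needs a long preparation. The aryne is flanked on both sides, and the attack at C5 occurs next to the benzyl group. A1 still needs reduction of the diaryl ketone to CH2 and a multi-step conversion of the CH2CO2Me arm into the bridge with ring B.
- Comparison: it has no desymmetrization problem and its key step is better precedented than the one chosen. Against this the chosen plan builds ring A with all three carbon substituents at the final oxidation level from simple chains and needs only three steps after the key step.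

**Alternative 2:** The cut removes the three outer phenol rings at their aryl–CH bonds. Excess Grignard reagent 3 would add to the three formyl groups of the trialdehyde A5 to give the triol A4 as a mixture of diastereomers, whose carbinol centres are removed later.
- Merits: it exploits the identity of the three outer rings and uses one commercial reagent three times. The end game is better than the chosen one: a single hydrogenolysis would remove three benzylic hydroxyls and five benzyl groups.
- Weak points: the difficulty is moved into A5. Its ring A needs two formyl groups on either side of the bridge and differentiated oxygens, and formylation of such a ring competes with the position between the oxygens. The two ring A aldehydes are hindered and deactivated by ortho and para alkoxy groups.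
- Comparison: the chosen plan has the longer end game, but it settles the ring A substitution pattern by construction and not by arene substitution.

**Alternative 3:** The cut removes both ring A benzyl groups and the bridge at once. With Pd(OAc)2, a triarylphosphine, norbornene and Cs2CO3 the iodoarene A7 would be benzylated at both ortho C–H positions by two equivalents of chloride 9 and then coupled at the ipso carbon with the styrene A8 to give the stilbene A6. One hydrogenation would then saturate the alkene and remove five benzyl groups.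
- Merits: this is clearly the shortest road, three bonds in one operation from very simple pieces, with the oxygens differentiated from the start.
- Weak points: both ortho positions of A7 are flanked by alkoxy groups, and the palladation step of this chemistry is sensitive to a neighbouring meta substituent. Each benzylation passes through oxidative addition of a benzyl chloride to a divalent palladacycle (a tetravalent palladium intermediate), and the termination is a Heck reaction of a 2,6-disubstituted arylpalladium species with a hindered styrene. Partial benzylation or early termination would give mixtures that are hard to separate.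
- Comparison: in step economy it is better than the chosen plan. The chosen plan sets against this a regiochemical outcome that does not depend on a triple cascade at a congested arene, and intermediates that can be purified after each bond formation.

Key step: step 9

Remark on the chemistry: the target has no stereocentre. The axially chiral allenoate 14 is used as the racemate and the adduct 17 as a mixture of isomers; both elements vanish when ring A aromatizes. The Grignard reagent 3 is taken as the commercial THF solution.

## Route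

Step 1
Reactants: 1 2-bromo-4-hydroxybenzaldehyde
Product: 2 4-(benzyloxy)-2-bromobenzaldehyde
Conditions: BnBr, K2CO3, DMF, rt
Reagents that add atoms: benzyl bromide, BrCc1ccccc1
Why: Williamson ether synthesis on an acidic para-formyl phenol; the aldehyde and the aryl bromide are inert.

Step 2
Reactants: 2 4-(benzyloxy)-2-bromobenzaldehyde; 3 4-(benzyloxy)phenylmagnesium bromide
Product: 4 rac-[4-(benzyloxy)-2-bromophenyl][4-(benzyloxy)phenyl]methanol
Conditions: THF, −78 °C to 0 °C; aq NH4Cl
Reagents that add atoms: none
Why: Grignard addition to the aldehyde; an aryl Grignard reagent does not exchange with the aryl bromide at this temperature, and the racemic carbinol centre is removed in step 3.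

Step 3
Reactants: 4 rac-[4-(benzyloxy)-2-bromophenyl][4-(benzyloxy)phenyl]methanol
Product: 5 4-(benzyloxy)-1-[4-(benzyloxy)benzyl]-2-bromobenzene
Conditions: Et3SiH (excess), CF3CO2H, CH2Cl2, 0 °C
Reagents that add atoms: none
Why: Ionic hydrogenation; the diarylmethyl cation, stabilized by two para alkoxy groups, forms at 0 °C and is trapped by the silane, while aryl benzyl ethers tolerate brief cold acid.

Step 4
Reactants: 5 4-(benzyloxy)-1-[4-(benzyloxy)benzyl]-2-bromobenzene
Product: 6 (E)-3-{5-(benzyloxy)-2-[4-(benzyloxy)benzyl]phenyl}prop-2-enoic acid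
Conditions: acrylic acid, Pd(OAc)2 (cat.), P(o-tol)3, Et3N, DMF, 100 °C; then aq HCl
Reagents that add atoms: acrylic acid, C=CC(=O)O
Why: Heck reaction of an aryl bromide with acrylic acid, which gives the (E)-cinnamic acid directly and saves a separate ester hydrolysis.

Step 5
Reactants: 6 (E)-3-{5-(benzyloxy)-2-[4-(benzyloxy)benzyl]phenyl}prop-2-enoic acid
Product: 7 3-{5-(benzyloxy)-2-[4-(benzyloxy)benzyl]phenyl}propanoic acid
Conditions: H2 (3 atm), RhCl(PPh3)3 (cat.), THF/EtOH, 50 °C
Reagents that add atoms: none
Why: Homogeneous hydrogenation of the conjugated alkene; unlike palladium on carbon, this rhodium catalyst does not hydrogenolyse aryl benzyl ethers.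

Step 6
Reactants: 8 methyl (triphenylphosphoranylidene)acetate; 9 4-(benzyloxy)benzyl chloride
Product: 11 methyl 3-[4-(benzyloxy)phenyl]-2-(triphenylphosphoranylidene)propanoate, via phosphonium chloride 10 (not isolated)
Conditions: MeCN, 60 °C; then aq NaOH, CH2Cl2, rt
Reagents that add atoms: none
Why: C-alkylation of a stabilized ylide by a reactive benzylic chloride, then deprotonation of the phosphonium salt to the fully substituted stabilized ylide, which is a stable solid.

Step 7
Reactants: 7 3-{5-(benzyloxy)-2-[4-(benzyloxy)benzyl]phenyl}propanoic acid; 11 methyl 3-[4-(benzyloxy)phenyl]-2-(triphenylphosphoranylidene)propanoate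
Product: 14 racemic methyl 2-[4-(benzyloxy)benzyl]-5-{5-(benzyloxy)-2-[4-(benzyloxy)benzyl]phenyl}penta-2,3-dienoate, via acid chloride 12 (not isolated), via ketene 13 (not isolated)
Conditions: (COCl)2, DMF (cat.), CH2Cl2, 0 °C to rt, evaporate; then slow addition to 11, Et3N, CH2Cl2, 0 °C to rt
Reagents that add atoms: none
Why: Acid chloride formation, dehydrochlorination to the ketene and Wittig olefination of the ketene carbonyl by the stabilized ylide, the standard route to α-substituted 2,3-dienoates; slow addition keeps the ketene concentration low, and the allene axis forms as the racemate.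

Step 8
Reactants: 15 tert-butyl acetoacetate; 9 4-(benzyloxy)benzyl chloride
Product: 16 tert-butyl 5-[4-(benzyloxy)phenyl]-3-oxopentanoate
Conditions: NaH, THF, 0 °C; n-BuLi, 0 °C; 9, 0 °C to rt; cold aq HCl
Reagents that add atoms: none
Why: γ-Alkylation of a β-keto ester dianion; the terminal carbanion is the more basic and more nucleophilic site and reacts cleanly with benzylic halides.

Step 9
Reactants: 16 tert-butyl 5-[4-(benzyloxy)phenyl]-3-oxopentanoate; 14 racemic methyl 2-[4-(benzyloxy)benzyl]-5-{5-(benzyloxy)-2-[4-(benzyloxy)benzyl]phenyl}penta-2,3-dienoate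
Product: 18 tert-butyl 3,5-bis[4-(benzyloxy)benzyl]-4-(2-{5-(benzyloxy)-2-[4-(benzyloxy)benzyl]phenyl}ethyl)-2,6-dihydroxybenzoate, via Michael adduct 17 (not isolated)
Conditions: 16, NaH, THF, 0 °C; n-BuLi, 0 °C; 14, −78 °C; MeOH (2 equiv), −78 °C to 40 °C; aq HCl
Reagents that add atoms: none
Why: Proposed new method: the sodium lithium dianion of 16 should attack with its more basic γ-carbon (C4) the central sp carbon (C5) of 14, the β-position of the allenoate, to give an ester dienolate. Methanol then protonates this dienolate, the strongest base present, to the β,γ-unsaturated ester 17 while the keto ester enolate at C2 stays intact; this enolate attacks the methyl ester carbon C1 and expels methoxide (Dieckmann condensation), and the resulting 2-acylcyclohexane-1,3-dione with an exocyclic alkylidene at C5 tautomerizes to the arene 18, which restores the bridge CH2. The closest known reaction types are the Michael-Dieckmann resorcinol synthesis from 3-oxoglutarate monoanions with allenoates or alkynoates and the γ-selective conjugate addition of 1,3-dicarbonyl dianions to unsaturated esters; new is the use of a simple β-keto ester dianion as the three-carbon donor toward an allenoate. Ring A closes in a 6-exo-trig acyl substitution of the enolate carbon C2 on the ester carbonyl C1. No stereocentre survives: the allene axis of 14 and the sp3 centres and alkene geometry of 17 are erased on aromatization. The step needs chemoselectivity (conjugate attack at C5 instead of attack at the ester carbonyl or deprotonation of the benzylic CH2 next to the allene) and site selectivity (C4 first, C2 second); the unhindered, strongly electrophilic sp carbon next to an α-branched ester should secure the first, the order of basicity within the dianion the second. The dianion is made without an amine base so that no secondary amine can add to the allenoate, and C-acylation should win over O-acylation because only the C-acylated product is drained as the aromatic bis-phenoxide.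

Step 10
Reactants: 18 tert-butyl 3,5-bis[4-(benzyloxy)benzyl]-4-(2-{5-(benzyloxy)-2-[4-(benzyloxy)benzyl]phenyl}ethyl)-2,6-dihydroxybenzoate
Product: 19 tert-butyl 3,5-bis[4-(benzyloxy)benzyl]-4-(2-{5-(benzyloxy)-2-[4-(benzyloxy)benzyl]phenyl}ethyl)-2-hydroxy-6-methoxybenzoate
Conditions: MeI (1.05 equiv), K2CO3, acetone, rt
Reagents that add atoms: iodomethane, CI
Why: Selective mono-O-alkylation of a 2,6-dihydroxybenzoate; the two hydroxyls are equivalent, and after the first methylation the remaining one is chelated to the ester carbonyl and should be alkylated much more slowly.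

Step 11
Reactants: 19 tert-butyl 3,5-bis[4-(benzyloxy)benzyl]-4-(2-{5-(benzyloxy)-2-[4-(benzyloxy)benzyl]phenyl}ethyl)-2-hydroxy-6-methoxybenzoate
Product: 21 2,4-bis[4-(benzyloxy)benzyl]-3-(2-{5-(benzyloxy)-2-[4-(benzyloxy)benzyl]phenyl}ethyl)-5-methoxyphenol, via benzoic acid 20 (not isolated)
Conditions: CF3CO2H/CH2Cl2 (1:4), 0 °C to rt; evaporate; then DMSO, 120 °C
Reagents that add atoms: none
Why: Acidolysis of the tert-butyl ester with loss of 2-methylpropene, then thermal protodecarboxylation of the 2-hydroxy-6-alkoxybenzoic acid, which is easy because ipso protonation at C2 is assisted by both ortho oxygens; aryl benzyl ethers tolerate brief dilute acid.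

Step 12
Reactants: 21 2,4-bis[4-(benzyloxy)benzyl]-3-(2-{5-(benzyloxy)-2-[4-(benzyloxy)benzyl]phenyl}ethyl)-5-methoxyphenol
Product: 22 3-{2-[5-hydroxy-2-(4-hydroxybenzyl)phenyl]ethyl}-2,4-bis(4-hydroxybenzyl)-5-methoxyphenol
Conditions: H2 (1 atm), Pd/C, EtOAc/MeOH, rt
Reagents that add atoms: none
Why: Hydrogenolysis of four aryl benzyl ethers under neutral conditions; the methyl ether, the diarylmethane CH2 groups and the bibenzyl bridge are inert.

## Compound list

1 | 2-bromo-4-hydroxybenzaldehyde | O=Cc1ccc(O)cc1Br | starting material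
2 | 4-(benzyloxy)-2-bromobenzaldehyde | O=Cc1ccc(OCc2ccccc2)cc1Br | intermediate
3 | 4-(benzyloxy)phenylmagnesium bromide | Br[Mg]c1ccc(OCc2ccccc2)cc1 | starting material
4 | rac-[4-(benzyloxy)-2-bromophenyl][4-(benzyloxy)phenyl]methanol | OC(c1ccc(OCc2ccccc2)cc1)c1ccc(OCc2ccccc2)cc1Br | intermediate
5 | 4-(benzyloxy)-1-[4-(benzyloxy)benzyl]-2-bromobenzene | Brc1cc(OCc2ccccc2)ccc1Cc1ccc(OCc2ccccc2)cc1 | intermediate
6 | (E)-3-{5-(benzyloxy)-2-[4-(benzyloxy)benzyl]phenyl}prop-2-enoic acid | OC(=O)/C=C/c1cc(OCc2ccccc2)ccc1Cc1ccc(OCc2ccccc2)cc1 | intermediate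
7 | 3-{5-(benzyloxy)-2-[4-(benzyloxy)benzyl]phenyl}propanoic acid | OC(=O)CCc1cc(OCc2ccccc2)ccc1Cc1ccc(OCc2ccccc2)cc1 | intermediate
8 | methyl (triphenylphosphoranylidene)acetate | COC(=O)C=P(c1ccccc1)(c1ccccc1)c1ccccc1 | starting material
9 | 4-(benzyloxy)benzyl chloride | ClCc1ccc(OCc2ccccc2)cc1 | starting material
10 | {3-[4-(benzyloxy)phenyl]-1-methoxy-1-oxopropan-2-yl}triphenylphosphonium chloride (not isolated) | COC(=O)C(Cc1ccc(OCc2ccccc2)cc1)[P+](c1ccccc1)(c1ccccc1)c1ccccc1.[Cl-] | intermediate
11 | methyl 3-[4-(benzyloxy)phenyl]-2-(triphenylphosphoranylidene)propanoate | COC(=O)C(Cc1ccc(OCc2ccccc2)cc1)=P(c1ccccc1)(c1ccccc1)c1ccccc1 | intermediate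
12 | 3-{5-(benzyloxy)-2-[4-(benzyloxy)benzyl]phenyl}propanoyl chloride (not isolated) | ClC(=O)CCc1cc(OCc2ccccc2)ccc1Cc1ccc(OCc2ccccc2)cc1 | intermediate
13 | 3-{5-(benzyloxy)-2-[4-(benzyloxy)benzyl]phenyl}prop-1-en-1-one, the ketene (not isolated) | O=C=CCc1cc(OCc2ccccc2)ccc1Cc1ccc(OCc2ccccc2)cc1 | intermediate
14 | racemic methyl 2-[4-(benzyloxy)benzyl]-5-{5-(benzyloxy)-2-[4-(benzyloxy)benzyl]phenyl}penta-2,3-dienoate | COC(=O)C(Cc1ccc(OCc2ccccc2)cc1)=C=CCc1cc(OCc2ccccc2)ccc1Cc1ccc(OCc2ccccc2)cc1 | intermediate
15 | tert-butyl acetoacetate | CC(=O)CC(=O)OC(C)(C)C | starting material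
16 | tert-butyl 5-[4-(benzyloxy)phenyl]-3-oxopentanoate | CC(C)(C)OC(=O)CC(=O)CCc1ccc(OCc2ccccc2)cc1 | intermediate
17 | 1-tert-butyl 7-methyl 4,6-bis[4-(benzyloxy)benzyl]-5-(2-{5-(benzyloxy)-2-[4-(benzyloxy)benzyl]phenyl}ethylidene)-3-oxoheptanedioate, mixture of isomers (not isolated) | CC(C)(C)OC(=O)CC(=O)C(Cc1ccc(OCc2ccccc2)cc1)C(=CCc1cc(OCc2ccccc2)ccc1Cc1ccc(OCc2ccccc2)cc1)C(Cc1ccc(OCc2ccccc2)cc1)C(=O)OC | intermediate
18 | tert-butyl 3,5-bis[4-(benzyloxy)benzyl]-4-(2-{5-(benzyloxy)-2-[4-(benzyloxy)benzyl]phenyl}ethyl)-2,6-dihydroxybenzoate | CC(C)(C)OC(=O)c1c(O)c(Cc2ccc(OCc3ccccc3)cc2)c(CCc2cc(OCc3ccccc3)ccc2Cc2ccc(OCc3ccccc3)cc2)c(Cc2ccc(OCc3ccccc3)cc2)c1O | intermediate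
19 | tert-butyl 3,5-bis[4-(benzyloxy)benzyl]-4-(2-{5-(benzyloxy)-2-[4-(benzyloxy)benzyl]phenyl}ethyl)-2-hydroxy-6-methoxybenzoate | CC(C)(C)OC(=O)c1c(O)c(Cc2ccc(OCc3ccccc3)cc2)c(CCc2cc(OCc3ccccc3)ccc2Cc2ccc(OCc3ccccc3)cc2)c(Cc2ccc(OCc3ccccc3)cc2)c1OC | intermediate
20 | 3,5-bis[4-(benzyloxy)benzyl]-4-(2-{5-(benzyloxy)-2-[4-(benzyloxy)benzyl]phenyl}ethyl)-2-hydroxy-6-methoxybenzoic acid (not isolated) | OC(=O)c1c(O)c(Cc2ccc(OCc3ccccc3)cc2)c(CCc2cc(OCc3ccccc3)ccc2Cc2ccc(OCc3ccccc3)cc2)c(Cc2ccc(OCc3ccccc3)cc2)c1OC | intermediate
21 | 2,4-bis[4-(benzyloxy)benzyl]-3-(2-{5-(benzyloxy)-2-[4-(benzyloxy)benzyl]phenyl}ethyl)-5-methoxyphenol | COc1cc(O)c(Cc2ccc(OCc3ccccc3)cc2)c(CCc2cc(OCc3ccccc3)ccc2Cc2ccc(OCc3ccccc3)cc2)c1Cc1ccc(OCc2ccccc2)cc1 | intermediate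
22 | 3-{2-[5-hydroxy-2-(4-hydroxybenzyl)phenyl]ethyl}-2,4-bis(4-hydroxybenzyl)-5-methoxyphenol | COc1cc(O)c(Cc2ccc(O)cc2)c(CCc2cc(O)ccc2Cc2ccc(O)cc2)c1Cc1ccc(O)cc1 | target

## Step count and risks

Total: 12 steps. Longest linear sequence: 10 steps (steps 1 to 5, 7, 9 to 12).

**Step 9 (key step, proposed new method).** Several processes could divert it:
- deprotonation of the allenoate at the benzylic CH2 next to the allene by the strongly basic dianion, with isomerization to the conjugated dienoate instead of conjugate addition;
- attack at the ester carbonyl;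
- stalling of the Dieckmann step if the dienolate is not protonated;
- O-acylation to an enol lactone.

Fallback by known reactions only, setting out from bromide 5 and chloride 9 and rejoining the route at the target 22. Commercial 3-hydroxy-5-methoxybenzaldehyde F1 would be O-benzylated (BnBr, K2CO3) to 3-(benzyloxy)-5-methoxybenzaldehyde F2. Bromination (Br2, NaOAc, AcOH) at the two positions para to an alkoxy group would give 3-(benzyloxy)-2,6-dibromo-5-methoxybenzaldehyde F3. Double Negishi coupling (Pd(OAc)2, SPhos, THF) with [4-(benzyloxy)benzyl]zinc chloride F4, made from 9 with zinc dust and LiCl, would give 3-(benzyloxy)-2,6-bis[4-(benzyloxy)benzyl]-5-methoxybenzaldehyde F5. Wittig methylenation (Ph3P=CH2) would give 1-(benzyloxy)-2,4-bis[4-(benzyloxy)benzyl]-3-ethenyl-5-methoxybenzene F6. A Heck reaction of F6 with 5 (Pd(OAc)2, P(o-tol)3, Et3N) would give 1-(benzyloxy)-2,4-bis[4-(benzyloxy)benzyl]-3-[(E)-2-{5-(benzyloxy)-2-[4-(benzyloxy)benzyl]phenyl}ethenyl]-5-methoxybenzene F7, the same compound as A6. Hydrogenation over Pd/C would saturate the alkene and remove all five benzyl groups to give 22.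

**Step 7.** Triethylamine could isomerize the allenoate to the conjugated 2,4-dienoate through its benzylic hydrogens, and the ketene could dimerize before it meets the hindered ylide. Fallback from acid 7, rejoining at 14. Activation of 7 with 1,1'-carbonyldiimidazole and reaction with potassium methyl malonate, MgCl2 and Et3N (decarboxylative Claisen condensation) would give methyl 5-{5-(benzyloxy)-2-[4-(benzyloxy)benzyl]phenyl}-3-oxopentanoate F8. C-Benzylation with 9 (K2CO3, acetone) would give methyl 2-[4-(benzyloxy)benzyl]-5-{5-(benzyloxy)-2-[4-(benzyloxy)benzyl]phenyl}-3-oxopentanoate F9. Triflation of its enolate (LiN(SiMe3)2, Tf2O, −78 °C) would give methyl 2-[4-(benzyloxy)benzyl]-5-{5-(benzyloxy)-2-[4-(benzyloxy)benzyl]phenyl}-3-{[(trifluoromethyl)sulfonyl]oxy}pent-2-enoate F10. A second equivalent of LiN(SiMe3)2 would eliminate triflate toward the CH2 group and give 14.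

**Step 10.** Methylation could run on to the dimethyl ether or stay incomplete, because both hindered phenols are chelated and lie next to benzyl groups. Fallback from 18, rejoining at 21. Ester cleavage and decarboxylation of 18 (CF3CO2H/CH2Cl2, then heat) would give the symmetric resorcinol 4,6-bis[4-(benzyloxy)benzyl]-5-(2-{5-(benzyloxy)-2-[4-(benzyloxy)benzyl]phenyl}ethyl)benzene-1,3-diol F11. This would be methylated with a deficit of MeI (K2CO3, acetone) under statistical control, with recycling of recovered F11, to give 21.

**Step 11.** Ipso protonation of the very electron-rich ring A could cause loss or migration of a 4-(benzyloxy)benzyl group in acid, the tert-butyl cation could alkylate an arene, and loss of CO2 could be sluggish. Fallback with an ester that is removed without acid, setting out from 9 and 14 and rejoining at acid 20. Commercial allyl acetoacetate F12 would be alkylated as in step 8 to allyl 5-[4-(benzyloxy)phenyl]-3-oxopentanoate F13. Annulation with 14 as in step 9 would give allyl 3,5-bis[4-(benzyloxy)benzyl]-4-(2-{5-(benzyloxy)-2-[4-(benzyloxy)benzyl]phenyl}ethyl)-2,6-dihydroxybenzoate F14. Methylation as in step 10 would give allyl 3,5-bis[4-(benzyloxy)benzyl]-4-(2-{5-(benzyloxy)-2-[4-(benzyloxy)benzyl]phenyl}ethyl)-2-hydroxy-6-methoxybenzoate F15. Allyl transfer to morpholine with Pd(PPh3)4 (zerovalent palladium) would give 20, which is decarboxylated thermally to 21.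

**Step 3.** The diarylmethyl cation could alkylate a second electron-rich arene (Friedel-Crafts self-condensation), and a benzyl ether could be partly lost. Fallback from aldehyde 2, rejoining at 5. Reduction with NaBH4 would give [4-(benzyloxy)-2-bromophenyl]methanol F16, and PBr3 would give 4-(benzyloxy)-2-bromo-1-(bromomethyl)benzene F17. Suzuki coupling with commercial 4-(benzyloxy)phenylboronic acid F18 (Pd(PPh3)4, Na2CO3) at the benzylic C–Br bond, which adds to zerovalent palladium faster than the electron-rich aryl bromide, would give 5.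

## Further compounds

F1 | step 9 | 3-hydroxy-5-methoxybenzaldehyde | COc1cc(O)cc(C=O)c1
F2 | step 9 | 3-(benzyloxy)-5-methoxybenzaldehyde | COc1cc(OCc2ccccc2)cc(C=O)c1
F3 | step 9 | 3-(benzyloxy)-2,6-dibromo-5-methoxybenzaldehyde | COc1cc(OCc2ccccc2)c(Br)c(C=O)c1Br
F4 | step 9 | [4-(benzyloxy)benzyl]zinc chloride | Cl[Zn]Cc1ccc(OCc2ccccc2)cc1
F5 | step 9 | 3-(benzyloxy)-2,6-bis[4-(benzyloxy)benzyl]-5-methoxybenzaldehyde | COc1cc(OCc2ccccc2)c(Cc2ccc(OCc3ccccc3)cc2)c(C=O)c1Cc1ccc(OCc2ccccc2)cc1
F6 | step 9 | 1-(benzyloxy)-2,4-bis[4-(benzyloxy)benzyl]-3-ethenyl-5-methoxybenzene | COc1cc(OCc2ccccc2)c(Cc2ccc(OCc3ccccc3)cc2)c(C=C)c1Cc1ccc(OCc2ccccc2)cc1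
F7 | step 9 | 1-(benzyloxy)-2,4-bis[4-(benzyloxy)benzyl]-3-[(E)-2-{5-(benzyloxy)-2-[4-(benzyloxy)benzyl]phenyl}ethenyl]-5-methoxybenzene | COc1cc(OCc2ccccc2)c(Cc2ccc(OCc3ccccc3)cc2)c(/C=C/c2cc(OCc3ccccc3)ccc2Cc2ccc(OCc3ccccc3)cc2)c1Cc1ccc(OCc2ccccc2)cc1
F8 | step 7 | methyl 5-{5-(benzyloxy)-2-[4-(benzyloxy)benzyl]phenyl}-3-oxopentanoate | COC(=O)CC(=O)CCc1cc(OCc2ccccc2)ccc1Cc1ccc(OCc2ccccc2)cc1
F9 | step 7 | methyl 2-[4-(benzyloxy)benzyl]-5-{5-(benzyloxy)-2-[4-(benzyloxy)benzyl]phenyl}-3-oxopentanoate | COC(=O)C(Cc1ccc(OCc2ccccc2)cc1)C(=O)CCc1cc(OCc2ccccc2)ccc1Cc1ccc(OCc2ccccc2)cc1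
F10 | step 7 | methyl 2-[4-(benzyloxy)benzyl]-5-{5-(benzyloxy)-2-[4-(benzyloxy)benzyl]phenyl}-3-{[(trifluoromethyl)sulfonyl]oxy}pent-2-enoate | COC(=O)C(Cc1ccc(OCc2ccccc2)cc1)=C(OS(=O)(=O)C(F)(F)F)CCc1cc(OCc2ccccc2)ccc1Cc1ccc(OCc2ccccc2)cc1
F11 | step 10 | 4,6-bis[4-(benzyloxy)benzyl]-5-(2-{5-(benzyloxy)-2-[4-(benzyloxy)benzyl]phenyl}ethyl)benzene-1,3-diol | Oc1cc(O)c(Cc2ccc(OCc3ccccc3)cc2)c(CCc2cc(OCc3ccccc3)ccc2Cc2ccc(OCc3ccccc3)cc2)c1Cc1ccc(OCc2ccccc2)cc1
F12 | step 11 | allyl acetoacetate | CC(=O)CC(=O)OCC=C
F13 | step 11 | allyl 5-[4-(benzyloxy)phenyl]-3-oxopentanoate | C=CCOC(=O)CC(=O)CCc1ccc(OCc2ccccc2)cc1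
F14 | step 11 | allyl 3,5-bis[4-(benzyloxy)benzyl]-4-(2-{5-(benzyloxy)-2-[4-(benzyloxy)benzyl]phenyl}ethyl)-2,6-dihydroxybenzoate | C=CCOC(=O)c1c(O)c(Cc2ccc(OCc3ccccc3)cc2)c(CCc2cc(OCc3ccccc3)ccc2Cc2ccc(OCc3ccccc3)cc2)c(Cc2ccc(OCc3ccccc3)cc2)c1O
F15 | step 11 | allyl 3,5-bis[4-(benzyloxy)benzyl]-4-(2-{5-(benzyloxy)-2-[4-(benzyloxy)benzyl]phenyl}ethyl)-2-hydroxy-6-methoxybenzoate | C=CCOC(=O)c1c(O)c(Cc2ccc(OCc3ccccc3)cc2)c(CCc2cc(OCc3ccccc3)ccc2Cc2ccc(OCc3ccccc3)cc2)c(Cc2ccc(OCc3ccccc3)cc2)c1OC
F16 | step 3 | [4-(benzyloxy)-2-bromophenyl]methanol | OCc1ccc(OCc2ccccc2)cc1Br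
F17 | step 3 | 4-(benzyloxy)-2-bromo-1-(bromomethyl)benzene | BrCc1ccc(OCc2ccccc2)cc1Br
F18 | step 3 | 4-(benzyloxy)phenylboronic acid | OB(O)c1ccc(OCc2ccccc2)cc1
A1 | alternative 1 | methyl {3-(benzyloxy)-2-[4-(benzyloxy)benzyl]-6-[4-(benzyloxy)benzoyl]-5-methoxyphenyl}acetate | COc1cc(OCc2ccccc2)c(Cc2ccc(OCc3ccccc3)cc2)c(CC(=O)OC)c1C(=O)c1ccc(OCc2ccccc2)cc1
A2 | alternative 1 | 5-(benzyloxy)-6-[4-(benzyloxy)benzyl]-3-methoxy-2-(trimethylsilyl)phenyl trifluoromethanesulfonate | COc1cc(OCc2ccccc2)c(Cc2ccc(OCc3ccccc3)cc2)c(OS(=O)(=O)C(F)(F)F)c1[Si](C)(C)C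
A3 | alternative 1 | methyl 3-[4-(benzyloxy)phenyl]-3-oxopropanoate | COC(=O)CC(=O)c1ccc(OCc2ccccc2)cc1
A4 | alternative 2 | tris(diarylcarbinol) from the trialdehyde and three equivalents of 3, mixture of diastereomers | COc1cc(OCc2ccccc2)c(C(O)c2ccc(OCc3ccccc3)cc2)c(CCc2cc(OCc3ccccc3)ccc2C(O)c2ccc(OCc3ccccc3)cc2)c1C(O)c1ccc(OCc2ccccc2)cc1
A5 | alternative 2 | 4-(benzyloxy)-2-{2-[5-(benzyloxy)-2-formylphenyl]ethyl}-6-methoxybenzene-1,3-dicarbaldehyde | COc1cc(OCc2ccccc2)c(C=O)c(CCc2cc(OCc3ccccc3)ccc2C=O)c1C=O
A6 | alternative 3 | 1-(benzyloxy)-2,4-bis[4-(benzyloxy)benzyl]-3-[(E)-2-{5-(benzyloxy)-2-[4-(benzyloxy)benzyl]phenyl}ethenyl]-5-methoxybenzene | COc1cc(OCc2ccccc2)c(Cc2ccc(OCc3ccccc3)cc2)c(/C=C/c2cc(OCc3ccccc3)ccc2Cc2ccc(OCc3ccccc3)cc2)c1Cc1ccc(OCc2ccccc2)cc1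
A7 | alternative 3 | 1-(benzyloxy)-3-iodo-5-methoxybenzene | COc1cc(I)cc(OCc2ccccc2)c1
A8 | alternative 3 | 4-(benzyloxy)-1-[4-(benzyloxy)benzyl]-2-ethenylbenzene | C=Cc1cc(OCc2ccccc2)ccc1Cc1ccc(OCc2ccccc2)cc1
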